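**Readings.** The amounts in the two earlier runs show over-reaction product rising behind target.

| flask | substrate | reagent | capture agent | temperature | remark | time |
|---|---|---|---|---|---|---|
| south-west | 5 mM (in portions, 3) | 20 mM | 3 mM | 20 °C | run made earlier; portions every 12 h |  |
| south-east | 20 mM (in portions, 3) | 20 mM | 3 mM | 31 °C | run made earlier; portions every 12 h |  |
| alder | 10 mM (in portions, 3) | 20.0 mM | 3.00 mM | 25 °C | the portions of substrate follow each other after 12 h, the first at the start | 40 h |
| birch | 10 mM | 20.0 mM | 3.00 mM | 25 °C | everything together at the start | 40 h |

| run | time / h | target / % | over-reaction product / % | trapped intermediate / % |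
|---|---|---|---|---|
| south-west | 6.00 | 0 | 0 | 0 |
| south-west | 12.0 | 1.7 | 0 | 0.2 |
| south-west | 20.0 | 3.9 | 0.6 | 0.1 |
| south-west | 25.0 | 3.6 | 1.3 | 1.2 |
| south-west | 30.0 | 6.0 | 1.5 | 1.5 |
| south-east | 3.00 | 0.9 | 0.2 | 0.1 |
| south-east | 8.00 | 3.9 | 2.0 | 0.2 |
| south-east | 15.0 | 5.6 | 6.1 | 1.4 |
| south-east | 25.0 | 8.7 | 17.7 | 1.1 |
| south-east | 30.0 | 10.8 | 22.5 | 3.3 |

(scatter of a reading: 0.5 percentage points)

- which one finishes higher in share of target in all that became target or over-reaction product or trapped intermediate ("neither" within 2 percentage points) (alder / birch / neither)
- share of target in all that became target or over-reaction product or trapped intermediate, alder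
- share of target in all that became target or over-reaction product or trapped intermediate, birch

- what was read earlier has a scatter of 0.5 percentage points, one standard deviation

**Over-reaction rate.** In the south-east run, over-reaction product gains 16 percentage points between 15.0 h and 30.0 h. Dividing by that time and the mean target gives a reading of 0.133 h⁻¹. The south-west run reads 0.0182 h⁻¹. Interpolating geometrically in temperature gives my estimate of k_O, the first-order constant of target becoming over-reaction product: 0.0450 h⁻¹ at 25 °C.

**Survival share.** Let S be the fraction of target made that is still target at the end. With each portion reckoned as a steady feed from its addition to the end, alder gives 54.6%, its survival share. For a steady feed lasting L, S tends to whole when k_O L is small and to the inverse of k_O L when it is large. One minus exp(−k_O L), divided by k_O L, joins both ends.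

**Settings by hand.** Time: at fixed k_O, a longer L lowers S. Birch feeds for 40 h, so S is 46.4%. Portions: alder's later portions have a shorter L, so its S is 54.6%, higher than birch's. Capture agent: trapped intermediate takes a fraction f of what forms, read as 16.7% and 9.02% in the last south-west and south-east readings, with mean 12.8%. My reckoning, S times the remainder, gives alder 47.6% and birch 40.4%.

**The forecast.** It names alder: alder 45% (37% to 54%), birch 36% (28% to 45%). Its ground: “Dosing keeps the target younger, so it has less time to over-react.” My two values stand higher than its central values , inside its ranges.

**The result.** The flasks give alder the higher share: alder 43.8%, birch 34.4%.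

    substrate → open intermediate (k = 2.14 × 10⁻⁴ min⁻¹, Ea = 113 kJ mol⁻¹)
    reagent + open intermediate → target (k = 0.344 M⁻¹ min⁻¹, Ea = 67.0 kJ mol⁻¹)
    target → over-reaction product (k = 9.61 × 10⁻⁴ min⁻¹, Ea = 108 kJ mol⁻¹)
    open intermediate + capture agent → trapped intermediate (k = 0.190 M⁻¹ min⁻¹, Ea = 51.0 kJ mol⁻¹)
    (constants at 25 °C)

**Why alder.** The way substrate goes in is the main reason for the gap: with that difference taken away, birch being given alder's portions, birch's share moves from 34.4% to 43.8%. Alder's target against target plus over-reaction product stands at 47.5%, below its reckoned S of 54.6%. The share asked for is a selectivity: after 40.0 h alder holds 12.0% of its charge as target, less than birch's 13.1%, with substrate left at 70% against 60%.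

**Cold alder.** For alder repeated at 0 °C, k_O extrapolates to 4.86 × 10⁻⁴ h⁻¹, so S is 99.2%. That flask gives a share of 85.9%, with target 0.200% of the substrate charged, beside trapped intermediate 0.0303% and over-reaction product 0%.

The runs are calculated with made-up constants, and the scatter is random.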